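(Readings and results stem from a simulated flask for substances that don't exist; noise was put on by code.)

I was to read each flask at 6.0 min, later than the last reading of any earlier run, so I needed the level at which those runs stopped.

| flask | starting complex | incoming ligand | leaving ligand | remark | time |
|---|---|---|---|---|---|
| midnight | 0.80 M | 0.37 M | 0.40 M | run made earlier |  |
| noon | 0.80 M | 0.63 M | 0.40 M | run made earlier |  |
| summer | 0.80 M | 0.94 M | 0.40 M | run made earlier |  |
| violet | 0.80 M | 0.400 M | 0.400 M |  | 6.0 min |
| blue | 0.80 M | 0.800 M | 0.400 M |  | 6.0 min |
| green | 0.80 M | 0.960 M | 0.400 M |  | 6.0 min |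

| run | time / min | complex with two exchanged / % |
|---|---|---|
| midnight | 0.833 | 4.2 |
| midnight | 1.50 | 3.0 |
| midnight | 2.50 | 3.2 |
| midnight | 3.00 | 4.2 |
| midnight | 4.00 | 3.2 |
| noon | 0.417 | 9.9 |
| noon | 1.00 | 11.8 |
| noon | 2.00 | 11.9 |
| noon | 3.00 | 11.7 |
| noon | 4.00 | 12.0 |
| summer | 0.833 | 22.1 |
| summer | 1.50 | 21.2 |
| summer | 2.50 | 21.1 |
| summer | 3.00 | 20.1 |
| summer | 4.00 | 23.2 |

(readings scatter by 1 percentage point)

- the analysis behind the earlier runs scatters by 1 percentage point, standard deviation

* complex with two exchanged at the end, in percent of the starting complex charged, for each flask in turn (violet, blue, green)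

The noon run read 11.8% at 1.00 min and 12.0% at 4.00 min, a shift smaller than the scatter, so I averaged the readings of each run from 0.833 min on into a plateau of complex with two exchanged: 3.56% for midnight, 11.8% for noon and 21.5% for summer.

But these plateaus are not proportional to c(incoming ligand), so I treated a simulated plateau as the large part of each answer and reckoned the correction. From noon to summer I read 0.313 M⁻¹, the plateau gain: the rise of the plateau, as a fraction of the starting complex charged, per unit of c(incoming ligand), with c(starting complex) and c(leaving ligand) held. My own reckoning gave 4.50% for violet, 17.2% for blue and 22.2% for green.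

The forecast gave 4.5%, 17.1% and 22.1%, holding that “only the plateaus matter”. It differed from mine in blue and green by less than the scatter.

The flasks gave 4.67%, 16.6% and 22.0%.

    starting complex → decomposition product (k = 2.80 × 10⁻⁴ s⁻¹)
    incoming ligand ⇌ dormant form (K = 1.20, k = 0.430 s⁻¹)
    starting complex + incoming ligand → leaving ligand + complex with one exchanged (k = 2.00 M⁻¹ s⁻¹)
    complex with one exchanged + incoming ligand → leaving ligand + complex with two exchanged (k = 0.760 M⁻¹ s⁻¹)
    complex with two exchanged + incoming ligand → leaving ligand + complex with three exchanged (k = 0.810 M⁻¹ s⁻¹)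

In violet, incoming ligand, the limiting reagent, fell under a fiftieth of its charge by 0.0799 min, far sooner than the reading at 6.0 min. Complex with two exchanged stood at 4.67% after 3.00 min and 4.67% after 6.00 min, with 0% of the incoming ligand left. The plateau gain times the step from blue to green gives 5 percentage points, and green stood 5.4 points above blue. From violet to blue it gives 13 points, and blue stood 12 points above violet.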